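The octadecyl chain is cut between C8 and C9 (counted from the ester oxygen), deep inside the unbranched, unfunctionalised polymethylene segment, remote from the ester oxygen at C1 and from the catechol ring. Both carbons are plain primary sp3 centres, and the key step exploits this with a copper-catalysed alkyl–alkyl cross-coupling. Decylmagnesium bromide displaces bromide from 8-bromooctyl 2,3-dihydroxybenzoate, whose two phenols are masked in the same flask as trimethylsilyl ethers and released again on work-up, so the target forms in one operation. The coupling precursor comes in one step from 2,3-dihydroxybenzoic acid and 1,8-dibromooctane.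

Key step: step 2

Remark: the target has no stereocentre and no stereogenic double bond, so it is achiral and the route needs no stereocontrol. Decylmagnesium bromide is taken as the commercial ethereal solution (otherwise made from 1-bromodecane and Mg).

Step 1
Reactants: 1 2,3-dihydroxybenzoic acid; 2 1,8-dibromooctane
Product: 3 8-bromooctyl 2,3-dihydroxybenzoate
Conditions: KHCO3 (1.2 equiv), 2 (5 equiv), DMF, 50 °C, N2
Reagents that add atoms: none
Why: SN2 O-alkylation of the potassium carboxylate (carboxylate alkylation), in which bicarbonate deprotonates only the CO2H and leaves both phenols protonated and non-nucleophilic, while the excess of 2 (recoverable) suppresses esterification at both ends of the dibromide.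

Step 2
Reactants: 3 8-bromooctyl 2,3-dihydroxybenzoate; 4 decylmagnesium bromide
Product: 7 Gentiside E (octadecyl 2,3-dihydroxybenzoate), via 8-bromooctyl 2,3-bis(trimethylsilyloxy)benzoate 5 (not isolated), via octadecyl 2,3-bis(trimethylsilyloxy)benzoate 6 (not isolated)
Conditions: (i) HMDS, cat. (NH4)2SO4, neat, 80 °C, then volatiles removed in vacuo; (ii) 4 (1.5 equiv, slow addition), Li2CuCl4 (3 mol%), NMP (4 equiv), THF, 0 °C; (iii) 1 M HCl, THF/MeOH, rt
Reagents that add atoms: hexamethyldisilazane, C[Si](C)(C)N[Si](C)(C)C (supplies the Me3Si groups of 5 and 6; none of its atoms remain in 7)
Why: This is a Kochi–Cahiez copper-catalysed alkyl–alkyl Grignard cross-coupling: 4 transmetalates to Cu(I) to give a decylcuprate, which attacks the primary C–Br carbon of 5 in an SN2-type oxidative addition, and reductive elimination from the dialkylcopper(III) species forms the C8–C9 bond and returns Cu(I). Two primary sp3 carbons are joined, so no ring is closed and no stereocentre is created. The step needs chemoselectivity for C–Br substitution over 1,2-addition to the aryl ester and over protonolysis of 4 by the phenols; the transient bis-silylation to 5 removes the acidic O–H groups (NH3 and excess HMDS are stripped off before the coupling), and NMP, slow addition and 0 °C keep the concentration of free 4 low while the ester of 5 is deactivated by its electron-donating silyloxy groups, one of them ortho to it. Any Si–O cleavage by 4 would only give a magnesium phenoxide, which is still a masked phenol, and the silyl ethers of 6 hydrolyse in the acidic work-up to give 7.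

Compound list
1 | 2,3-dihydroxybenzoic acid | O=C(O)c1cccc(O)c1O | starting material
2 | 1,8-dibromooctane | BrCCCCCCCCBr | starting material
3 | 8-bromooctyl 2,3-dihydroxybenzoate | BrCCCCCCCCOC(=O)c1cccc(O)c1O | intermediate
4 | decylmagnesium bromide | CCCCCCCCCC[Mg]Br | starting material
5 | 8-bromooctyl 2,3-bis(trimethylsilyloxy)benzoate | BrCCCCCCCCOC(=O)c1cccc(O[Si](C)(C)C)c1O[Si](C)(C)C | intermediate
6 | octadecyl 2,3-bis(trimethylsilyloxy)benzoate | CCCCCCCCCCCCCCCCCCOC(=O)c1cccc(O[Si](C)(C)C)c1O[Si](C)(C)C | intermediate
7 | Gentiside E (octadecyl 2,3-dihydroxybenzoate) | CCCCCCCCCCCCCCCCCCOC(=O)c1cccc(O)c1O | target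

Total step count: 2
Longest linear sequence: 2 steps (1 → 3 → 7)

Steps most likely to fail (the route has only two steps, so both are ranked):

1. Step 2. The Grignard reagent may add to the benzoate carbonyl in competition with the copper-catalysed substitution. The silyl masks may be lost early, so that magnesium phenoxides precipitate and stall the coupling. The Grignard reagent may homocouple, and traces of copper may promote air oxidation of the catechol during work-up. The fallback sets out from 1 and comes back to the route at 7, and avoids basic organometallics altogether. Carboxylate alkylation of 1 with 9-bromonon-1-ene (KHCO3, DMF, 50 °C) should give non-8-en-1-yl 2,3-dihydroxybenzoate F1. Olefin cross-metathesis of F1 with an excess of undec-1-ene (Grubbs second-generation catalyst, CH2Cl2, 40 °C, ethene purged) should form the same C8–C9 link as a C=C bond in octadec-8-en-1-yl 2,3-dihydroxybenzoate F2, expected as an E/Z mixture. Hydrogenation of F2 (H2, Pd/C, EtOAc, rt) converges both isomers on 7.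

2. Step 1. Over-alkylation may occur, either as O-alkylation of a phenol or as esterification at both ends of the dibromide, and the catechol may be oxidised by air under basic conditions. The fallback sets out from 1 and comes back at 3. Fischer esterification of 1 with commercial 8-bromooctan-1-ol (cat. TsOH, toluene, Dean–Stark reflux) replaces the carboxylate SN2 reaction by acid-catalysed acyl substitution. Under acid the phenols cannot be alkylated, and the monofunctional alcohol cannot give a diester.

Further compounds
F1 | step 2 | non-8-en-1-yl 2,3-dihydroxybenzoate | C=CCCCCCCCOC(=O)c1cccc(O)c1O
F2 | step 2 | octadec-8-en-1-yl 2,3-dihydroxybenzoate (E isomer drawn; E/Z mixture expected) | CCCCCCCCC/C=C/CCCCCCCOC(=O)c1cccc(O)c1O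
F0 | step 1 | none | none
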